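**Plan**

- Retrosynthesis: after removing two protecting groups (the C5 O-methyl and the ring D O-benzyl), ring C is cut at O1–C8a and C4–C4a together. This gives an aryne across C4a–C8a of ring A and ethyl (S)-3-hydroxy-3-phenylpropanoate.
- Enabling feature: ring A is hexasubstituted, and its neighbouring carbons C8a and C4a hold the two ends (O1 and the C4 carbonyl) of the chain O1–C2–C3–C4. One aryne can therefore take up both ends of a β-hydroxy ester.
- The aryne precursor, an ortho-silylaryl triflate, is cut at C8–CH2 (Friedel–Crafts benzylation) and traced to 3,4,5-trimethoxyphenol and 2-hydroxy-5-methoxybenzaldehyde.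
- Forward order: ring D is joined to the brominated ring A phenol, the bromophenol becomes the silyl triflate, ring C is closed last by the aryne annulation, and the two ethers are then cleaved.
- Stereochemistry: the only stereocentre, C2 (S), is bought with the hydroxy ester, and its C–O bond is never broken.

Key step: step 7

Remark on the chemistry: flavanone numbering is used throughout (O1, C2–C4, C4a, C5–C8, C8a). Ring A is the benzo ring, ring B the C2 phenyl, ring C the pyranone and ring D the aryl ring of the C8 benzyl group. The stereodescriptor in the target SMILES corresponds to 2S.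

**Route**

Step 1
Reactants: 1 2-hydroxy-5-methoxybenzaldehyde
Product: 2 2-(benzyloxy)-5-methoxybenzaldehyde
Conditions: BnBr, K2CO3, DMF, rt
Reagents that add atoms: benzyl bromide, BrCc1ccccc1
Why: Williamson etherification, in which the phenoxide formed by K2CO3 displaces bromide from benzyl bromide while the aldehyde is inert.

Step 2
Reactants: 2 2-(benzyloxy)-5-methoxybenzaldehyde
Product: 3 [2-(benzyloxy)-5-methoxyphenyl]methanol
Conditions: NaBH4, MeOH, 0 °C
Reagents that add atoms: none
Why: Borohydride reduction of an aryl aldehyde to the benzylic alcohol, which leaves both aryl ethers untouched.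

Step 3
Reactants: 4 3,4,5-trimethoxyphenol
Product: 5 2-bromo-3,4,5-trimethoxyphenol
Conditions: NBS (1.0 equiv), CH2Cl2, −78 → 0 °C
Reagents that add atoms: N-bromosuccinimide, O=C1CCC(=O)N1Br
Why: Electrophilic aromatic bromination in which the two free positions of the symmetrical phenol are equivalent, and the first bromine should deactivate the ring enough for one equivalent of NBS at low temperature to stop at the monobromide.

Step 4
Reactants: 5 2-bromo-3,4,5-trimethoxyphenol; 3 [2-(benzyloxy)-5-methoxyphenyl]methanol
Product: 6 2-[2-(benzyloxy)-5-methoxybenzyl]-6-bromo-3,4,5-trimethoxyphenol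
Conditions: TsOH·H2O (10 mol %), HFIP/CH2Cl2, rt
Reagents that add atoms: none
Why: Friedel–Crafts benzylation, in which acid ionises the ortho-alkoxybenzylic alcohol to a stabilised cation that is captured at the only unsubstituted carbon of the bromophenol (ortho to OH, para to a methoxy group), so that neither regioisomers nor double benzylation can arise.

Step 5
Reactants: 6 2-[2-(benzyloxy)-5-methoxybenzyl]-6-bromo-3,4,5-trimethoxyphenol
Product: 7 {2-[2-(benzyloxy)-5-methoxybenzyl]-6-bromo-3,4,5-trimethoxyphenoxy}trimethylsilane
Conditions: HMDS, THF, 70 °C; evaporation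
Reagents that add atoms: hexamethyldisilazane, C[Si](C)(C)N[Si](C)(C)C
Why: O-Silylation of the phenol with HMDS, driven by loss of ammonia, places the silyl group ortho to bromine ready for migration.

Step 6
Reactants: 7 {2-[2-(benzyloxy)-5-methoxybenzyl]-6-bromo-3,4,5-trimethoxyphenoxy}trimethylsilane
Product: 10 2-[2-(benzyloxy)-5-methoxybenzyl]-3,4,5-trimethoxy-6-(trimethylsilyl)phenyl trifluoromethanesulfonate, via aryllithium 8 (not isolated), via lithium silylphenoxide 9 (not isolated)
Conditions: n-BuLi, THF, −78 °C; then Tf2O, −78 → 0 °C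
Reagents that add atoms: trifluoromethanesulfonic anhydride, O=S(=O)(OS(=O)(=O)C(F)(F)F)C(F)(F)F
Why: Bromine–lithium exchange outruns any deprotonation at −78 °C, the ortho-silyloxy aryllithium undergoes retro-Brook (anionic 1,3 O-to-C silyl) rearrangement to the lithium phenoxide, and Tf2O traps this on oxygen, which is the standard way to ortho-silylaryl triflates.

Step 7
Reactants: 10 2-[2-(benzyloxy)-5-methoxybenzyl]-3,4,5-trimethoxy-6-(trimethylsilyl)phenyl trifluoromethanesulfonate; 11 ethyl (3S)-3-hydroxy-3-phenylpropanoate
Product: 14 (2S)-8-[2-(benzyloxy)-5-methoxybenzyl]-5,6,7-trimethoxyflavanone, via aryne 12 (not isolated), via caesium aryl 13 (not isolated)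
Conditions: CsF (3 equiv), 18-crown-6, THF, −20 → 0 °C; pH 7 buffer quench
Reagents that add atoms: none
Why: Proposed new method: fluoride removes the silyl group and triflate departs to give aryne 12 (C4a≡C8a); the fluoride-activated hydroxyl oxygen of 11 adds to C8a, and the aryl anion 13 formed at C4a attacks the neighbouring ester carbonyl in an addition–elimination that expels ethoxide, so that O1–C8a and C4–C4a form in one flask. The closest known reaction types are the annulation of arynes with methyl salicylates to xanthones, the O–H insertion of arynes into aliphatic alcohols and the C–O insertion of arynes into carboxylic acids that leads to chroman-4-ones; an aliphatic β-hydroxy ester as the partner is the untested part. Ring C closes by 6-exo-trig attack of the C4a carbanion on the ester carbonyl, a formal [4+2] annulation across C4a–C8a. No stereocentre is created: C2 arrives as the S carbinol carbon of 11 and its C–O bond is never broken, so the configuration should be kept as long as retro-aldol cleavage of the alkoxide and base-induced retro-oxa-Michael opening of 14 are held back by using fluoride as the only base at or below 0 °C and a buffered quench. The selectivity needed is regiochemical: the inductively withdrawing C5 methoxy group beside C4a distorts the aryne so that oxygen attacks the distal C8a and the charge develops at C4a, which should override the weaker steric bias of the C8 benzyl group. Acylation of the C4a anion rather than its protonation is favoured by the six-membered intramolecular transition state and the aprotic solvent.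

Step 8
Reactants: 14 (2S)-8-[2-(benzyloxy)-5-methoxybenzyl]-5,6,7-trimethoxyflavanone
Product: 15 (2S)-5-hydroxy-8-(2-hydroxy-5-methoxybenzyl)-6,7-dimethoxyflavanone (CNP0191546.1)
Conditions: BCl3, C6HMe5, CH2Cl2, −78 → 0 °C; MeOH/H2O
Reagents that add atoms: none
Why: Lewis-acid ether cleavage, in which BCl3 chelated between the C4 carbonyl and the C5 oxygen removes only the peri methyl group and cleaves the benzyl ether at low temperature with pentamethylbenzene trapping the benzyl cation, while the unchelated methyl ethers at C6, C7 and on ring D and the C2 stereocentre should survive.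

**Compound list**

1 | 2-hydroxy-5-methoxybenzaldehyde | COc1ccc(O)c(C=O)c1 | starting material
2 | 2-(benzyloxy)-5-methoxybenzaldehyde | COc1ccc(OCc2ccccc2)c(C=O)c1 | intermediate
3 | [2-(benzyloxy)-5-methoxyphenyl]methanol | COc1ccc(OCc2ccccc2)c(CO)c1 | intermediate
4 | 3,4,5-trimethoxyphenol | COc1cc(O)cc(OC)c1OC | starting material
5 | 2-bromo-3,4,5-trimethoxyphenol | COc1cc(O)c(Br)c(OC)c1OC | intermediate
6 | 2-[2-(benzyloxy)-5-methoxybenzyl]-6-bromo-3,4,5-trimethoxyphenol | COc1ccc(OCc2ccccc2)c(Cc2c(O)c(Br)c(OC)c(OC)c2OC)c1 | intermediate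
7 | {2-[2-(benzyloxy)-5-methoxybenzyl]-6-bromo-3,4,5-trimethoxyphenoxy}trimethylsilane | COc1ccc(OCc2ccccc2)c(Cc2c(O[Si](C)(C)C)c(Br)c(OC)c(OC)c2OC)c1 | intermediate
8 | {3-[2-(benzyloxy)-5-methoxybenzyl]-4,5,6-trimethoxy-2-[(trimethylsilyl)oxy]phenyl}lithium | COc1ccc(OCc2ccccc2)c(Cc2c(O[Si](C)(C)C)c([Li])c(OC)c(OC)c2OC)c1 | intermediate
9 | lithium 2-[2-(benzyloxy)-5-methoxybenzyl]-3,4,5-trimethoxy-6-(trimethylsilyl)phenolate | COc1ccc(OCc2ccccc2)c(Cc2c([O-])c([Si](C)(C)C)c(OC)c(OC)c2OC)c1.[Li+] | intermediate
10 | 2-[2-(benzyloxy)-5-methoxybenzyl]-3,4,5-trimethoxy-6-(trimethylsilyl)phenyl trifluoromethanesulfonate | COc1ccc(OCc2ccccc2)c(Cc2c(OC)c(OC)c(OC)c([Si](C)(C)C)c2OS(=O)(=O)C(F)(F)F)c1 | intermediate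
11 | ethyl (3S)-3-hydroxy-3-phenylpropanoate | O[C@H](c1ccccc1)CC(=O)OCC | starting material
12 | 3-[2-(benzyloxy)-5-methoxybenzyl]-4,5,6-trimethoxybenzyne (1,2-didehydrobenzene; triple bond C4a≡C8a in flavanone numbering) | COC1=C(OC)C(OC)=C(Cc2cc(OC)ccc2OCc2ccccc2)C#C1 | intermediate
13 | caesium salt of the C4a aryl anion of ethyl (3S)-3-{2-[2-(benzyloxy)-5-methoxybenzyl]-3,4,5-trimethoxyphenoxy}-3-phenylpropanoate (carbanion ortho to the ether oxygen) | CCOC(=O)C[C@H](Oc1c(Cc2cc(OC)ccc2OCc2ccccc2)c(OC)c(OC)c(OC)[c-]1)c1ccccc1.[Cs+] | intermediate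
14 | (2S)-8-[2-(benzyloxy)-5-methoxybenzyl]-5,6,7-trimethoxy-2-phenylchroman-4-one | COc1ccc(OCc2ccccc2)c(Cc2c(OC)c(OC)c(OC)c3c2O[C@H](c2ccccc2)CC3=O)c1 | intermediate
15 | (2S)-5-hydroxy-8-(2-hydroxy-5-methoxybenzyl)-6,7-dimethoxy-2-phenylchroman-4-one (CNP0191546.1) | COc1ccc(O)c(Cc2c(OC)c(OC)c(O)c3c2O[C@H](c2ccccc2)CC3=O)c1 | target

**Step count**

Total: 8 steps. Longest linear sequence: 7 steps (steps 1, 2, 4, 5, 6, 7, 8, from aldehyde 1).

**Steps most likely to fail**

Step 7 (proposed new method). What may go wrong: the C4a carbanion is quenched by proton transfer before it acylates, so that the sequence halts after O-arylation. The proton can come from a second molecule of 11, from bifluoride or from the α-methylene of its own chain. Enolisation followed by β-elimination of the aryloxide, retro-aldol cleavage of the alkoxide, or capture of C8a by the ring D ether oxygen would lose further material. The fallback uses known chemistry and closes ring C stepwise. It sets out from 10 and 11 and runs the known O–H insertion of an aryne into an aliphatic alcohol on purpose (CsF, MeCN, rt, with acetonitrile as the proton source) to give ethyl (3S)-3-{2-[2-(benzyloxy)-5-methoxybenzyl]-3,4,5-trimethoxyphenoxy}-3-phenylpropanoate F1. The ester is cleaved under near-neutral conditions (Me3SnOH, 1,2-dichloroethane, 70 °C) to (3S)-3-{2-[2-(benzyloxy)-5-methoxybenzyl]-3,4,5-trimethoxyphenoxy}-3-phenylpropanoic acid F2. Intramolecular Friedel–Crafts acylation at C4a, the only unsubstituted and strongly activated position of ring A (TFAA, CH2Cl2, 0 °C), then closes ring C and returns to the route at 14. None of these bond changes involves the stereocentre.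

Step 8. What may go wrong: the longer exposure to BCl3 that the benzyl ether requires causes loss of a second methyl group (at C6), re-benzylation of ring D by the liberated benzyl cation, or partial racemisation through Lewis-acid-assisted opening of the benzylic C2–O1 bond. The fallback separates the two cleavages so that no benzyl cation is ever formed. It sets out from 14: neutral hydrogenolysis (H2, Pd/C, EtOAc, rt) should give (2S)-8-(2-hydroxy-5-methoxybenzyl)-5,6,7-trimethoxy-2-phenylchroman-4-one F3. A brief chelation-controlled demethylation of the C5 ether alone (BCl3, 2.2 equiv, CH2Cl2, −78 °C) then comes back to the route at 15.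

Step 6. What may go wrong: in the fully substituted ring the O-to-C silyl shift is slow, so the aryllithium is protonated and bromine is lost without silylation; or the hindered lithium phenoxide is triflated incompletely and the silyl group is lost on work-up. The fallback makes the C–Si bond by intermolecular trapping of a dianion and triflates an isolated phenol. It sets out from 6: n-BuLi (2.2 equiv, THF, −78 °C) forms the O,C-dilithio species, and excess TMSCl should give {2-[2-(benzyloxy)-5-methoxybenzyl]-3,4,5-trimethoxy-6-(trimethylsilyl)phenoxy}trimethylsilane F4. K2CO3 in MeOH removes the O-silyl group to give 2-[2-(benzyloxy)-5-methoxybenzyl]-3,4,5-trimethoxy-6-(trimethylsilyl)phenol F5. Triflation with PhNTf2 and Cs2CO3 in THF at rt comes back to the route at 10.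

**Further compounds**

F1 | step 7 | ethyl (3S)-3-{2-[2-(benzyloxy)-5-methoxybenzyl]-3,4,5-trimethoxyphenoxy}-3-phenylpropanoate | CCOC(=O)C[C@H](Oc1cc(OC)c(OC)c(OC)c1Cc1cc(OC)ccc1OCc1ccccc1)c1ccccc1
F2 | step 7 | (3S)-3-{2-[2-(benzyloxy)-5-methoxybenzyl]-3,4,5-trimethoxyphenoxy}-3-phenylpropanoic acid | OC(=O)C[C@H](Oc1cc(OC)c(OC)c(OC)c1Cc1cc(OC)ccc1OCc1ccccc1)c1ccccc1
F3 | step 8 | (2S)-8-(2-hydroxy-5-methoxybenzyl)-5,6,7-trimethoxy-2-phenylchroman-4-one | COc1ccc(O)c(Cc2c(OC)c(OC)c(OC)c3c2O[C@H](c2ccccc2)CC3=O)c1
F4 | step 6 | {2-[2-(benzyloxy)-5-methoxybenzyl]-3,4,5-trimethoxy-6-(trimethylsilyl)phenoxy}trimethylsilane | COc1ccc(OCc2ccccc2)c(Cc2c(O[Si](C)(C)C)c([Si](C)(C)C)c(OC)c(OC)c2OC)c1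
F5 | step 6 | 2-[2-(benzyloxy)-5-methoxybenzyl]-3,4,5-trimethoxy-6-(trimethylsilyl)phenol | COc1ccc(OCc2ccccc2)c(Cc2c(O)c([Si](C)(C)C)c(OC)c(OC)c2OC)c1
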